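The product is what this meeting counted, in millimolar and not in percent, because the question is how much target stands at the end when more substrate meets the same reagent.

| flask | substrate | reagent | remark | time |
|---|---|---|---|---|
| winter | 4.3 mM | 19 mM | run made earlier |  |
| dawn | 19 mM | 19 mM | run made earlier |  |
| spring | 77 mM | 19 mM | run made earlier |  |
| amber | 5.0 mM | 19.0 mM |  | 20 h |
| teal | 10 mM | 19.0 mM |  | 20 h |
| grey | 20 mM | 19.0 mM |  | 20 h |
| blue | 40 mM | 19.0 mM |  | 20 h |
| red | 80 mM | 19.0 mM |  | 20 h |

| run | time / h | target / % | substrate / % |
|---|---|---|---|
| winter | 5.00 | 2 | 2 |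
| winter | 10.0 | 14 | 3 |
| winter | 15.0 | 25 | 0 |
| winter | 20.0 | 37 | 0 |
| dawn | 5.00 | 1 | 5 |
| dawn | 10.0 | 4 | 0 |
| dawn | 15.0 | 8 | 0 |
| dawn | 20.0 | 12 | 4 |
| spring | 1.50 | 2 | 35 |
| spring | 4.00 | 2 | 9 |
| spring | 8.00 | 0 | 0 |
| spring | 20.0 | 2 | 0 |

(readings scatter by 2 percentage points)

- "hardly changes" means that all values lie within two and a half points (for a concentration: within two and a half percent of the largest)
- a step back or a flat step of under half a percent of the largest counts as no turn

* [target] at the end for amber, teal, grey, blue, red, in this order
* how that number moves from the first to the last of them (rises all the way / hardly changes / falls all the way / falls, then rises / rises, then falls)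

The chair opened with the last readings of the earlier runs. The analyst reported that winter, charged with 4.3 mM of substrate, reached a yield of 37 % at 20.0 h, which is 1.59 mM of target, and that dawn, charged with 19 mM, reached 12 %, which is 2.28 mM. So the charge rose 4.42 times, while the amount rose 1.43 times. She suspected a change of limiting reagent, though she granted that no run reads the reagent.

A colleague objected that spring's 2 % equals the scatter of 2 percentage points, and the meeting kept its 1.54 mM, less than dawn's amount, as a rough sign of direction.

The analyst then proposed one mark for the change of control: the crossing charge, the charge at which winter's yield gives dawn's amount. Dawn's amount divided by winter's yield gave her 6.16 mM, a reading that carries the scatter of both. Below it, with the reagent charge of these runs, she would reckon the target as winter's yield times the charge, so amber, at 5.0 mM and under the crossing, came to 1.85 mM. Since spring's rough amount stands lower than dawn's, she expected the amount to fall again past a peak, and she expected that peak somewhat above the crossing.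

The forecast, presented next, gave 1.8 mM, 2.3 mM, 2.3 mM, 1.5 mM and 0.8 mM, a row that rises, then falls, and stated: “The absolute amount therefore peaks near 10–20 mM and falls afterwards.” The analyst's crossing stood lower than teal's charge, and the minutes left open how far above the crossing the peak lay.

The flasks give 1.83 mM, 2.56 mM, 2.15 mM, 1.51 mM and 1.02 mM, a row that rises, then falls. Grey ended with 0.0990 % of its reagent charge left and 35.8 % of its substrate charge standing as intermediate A.

    substrate → intermediate A (k = 1.85 × 10⁻⁴ s⁻¹)
    2 reagent → self-condensation product (k = 5.56 × 10⁻⁴ M⁻¹ s⁻¹)
    reagent + intermediate D → intermediate E (k = 0.00675 M⁻¹ s⁻¹)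
    intermediate E → target (k = 1.19 × 10⁻⁵ s⁻¹)
    reagent + intermediate A → intermediate D (k = 0.0124 M⁻¹ s⁻¹)
    substrate + reagent ⇌ intermediate B (K = 72.0 M⁻¹, k = 5.41 × 10⁻⁴ M⁻¹ s⁻¹)
    intermediate B ⇌ intermediate C (K = 1.30, k = 4.87 × 10⁻⁶ s⁻¹)

The row turns at 11 mM, above the crossing charge of 6.16 mM read from the earlier runs. Amber, charged below that crossing, was reckoned at 1.85 mM and held 1.83 mM, which is 36.5 % of its substrate charge.

The earlier runs and the new flask are calculated with made-up constants; scatter was added.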